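Ring locants: C1 = C(OH)CH3, C2 = quaternary carbon (CH3, side chain), C3 = CH bearing the hydroxypropyl arm, C4 = alkylidene carbon, C5 and C6 = CH2. Everything rests on closing the six-membered ring at C1–C2, two carbons that are both electrophilic in the open-chain precursor: C1 is a methyl ketone carbonyl, C2 the β-carbon of a (Z)-enoate. SmI2 turns C1 into a nucleophilic ketyl, and one 6-exo cyclisation forms the ring and both fully substituted stereocentres, relayed from the auxiliary-set C3 centre by allylic strain. The precursor is an acyclic keto enoate; its ester carbon later carries the side chain (Negishi coupling).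

Key step: step 10

Remark: the ring locants C1–C6 defined above are used in the Why lines; systematic names carry their own locants.
Remark: (−)-MIB [(2S)-3-exo-morpholinoisoborneol] is taken to deliver the alkenyl group to the Si face of the aldehyde in step 20, as it does with simple aldehydes.

**Step 1**
Reactants: 1 δ-valerolactone (oxan-2-one)
Product: 4 5-[(tert-butyldiphenylsilyl)oxy]pentanoic acid, via sodium 5-hydroxypentanoate 2 (not isolated), via bis-silylated ester 3 (not isolated)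
Conditions: NaOH, MeOH/H2O, 60 °C; evaporate; t-BuPh2SiCl (2.2 equiv), imidazole, DMF, rt; then THF/H2O, AcOH, rt
Reagents that add atoms: sodium hydroxide, [Na+].[OH-]; tert-butyl(chloro)diphenylsilane, CC(C)(C)[Si](Cl)(c1ccccc1)c1ccccc1
Why: Saponification opens the lactone, exhaustive silylation follows, and the labile silyl ester is hydrolysed selectively while the primary silyl ether stays (lactone hydrolysis and silyl ether protection).

**Step 2**
Reactants: 4 5-[(tert-butyldiphenylsilyl)oxy]pentanoic acid; 5 (R)-4-benzyl-1,3-thiazolidine-2-thione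
Product: 6 (R)-4-benzyl-3-{5-[(tert-butyldiphenylsilyl)oxy]pentanoyl}-1,3-thiazolidine-2-thione
Conditions: EDC·HCl, DMAP (cat.), CH2Cl2, 0 °C → rt
Reagents that add atoms: none
Why: Carbodiimide activation with DMAP catalysis acylates the thiazolidinethione nitrogen (Steglich-type N-acylation).

**Step 3**
Reactants: 6 the N-acyl thiazolidinethione; 7 pent-4-enal
Product: 9 (R)-4-benzyl-3-[(2R,3S)-2-{3-[(tert-butyldiphenylsilyl)oxy]propyl}-3-hydroxyhept-6-enoyl]-1,3-thiazolidine-2-thione, via chlorotitanium enolate 8 (not isolated)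
Conditions: TiCl4 (1.05 equiv), i-Pr2NEt (1.1 equiv), N-methylpyrrolidinone (1.0 equiv), CH2Cl2, 0 °C; then 7, −78 → 0 °C
Reagents that add atoms: none
Why: Soft enolisation gives the (Z)-enolate 8, which should add to the aldehyde through a closed, non-chelated chair on the face away from the benzyl group, setting the future C3 centre and the neighbouring C4 carbinol syn, (2R,3S) (auxiliary-controlled titanium enolate aldol addition).

**Step 4**
Reactants: 9 the syn aldol adduct
Product: 10 (R)-4-benzyl-3-[(2R,3S)-3-[(tert-butyldimethylsilyl)oxy]-2-{3-[(tert-butyldiphenylsilyl)oxy]propyl}hept-6-enoyl]-1,3-thiazolidine-2-thione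
Conditions: TBSOTf, 2,6-lutidine, CH2Cl2, 0 °C
Reagents that add atoms: tert-butyldimethylsilyl trifluoromethanesulfonate, CC(C)(C)[Si](C)(C)OS(=O)(=O)C(F)(F)F
Why: The silyl triflate with a hindered pyridine base silylates the secondary alcohol without retro-aldol cleavage (silyl ether protection).

**Step 5**
Reactants: 10 the silylated aldol adduct
Product: 11 (2R,3S)-3-[(tert-butyldimethylsilyl)oxy]-2-{3-[(tert-butyldiphenylsilyl)oxy]propyl}hept-6-enal
Conditions: i-Bu2AlH (1.5 equiv), CH2Cl2, −78 °C; aq. potassium sodium tartrate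
Reagents that add atoms: none
Why: The activated thioimide accepts a single hydride at −78 °C and should give the aldehyde directly, with release of the auxiliary and no epimerisation of the α-centre (partial reduction of an N-acyl thiazolidinethione).

**Step 6**
Reactants: 11 the aldehyde
Product: 12 (3S,4S)-1,1-dibromo-4-[(tert-butyldimethylsilyl)oxy]-3-{3-[(tert-butyldiphenylsilyl)oxy]propyl}octa-1,7-diene
Conditions: CBr4, PPh3, 2,6-lutidine, CH2Cl2, 0 °C
Reagents that add atoms: carbon tetrabromide, BrC(Br)(Br)Br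
Why: The dibromomethylene ylide made from CBr4 and PPh3 olefinates the aldehyde, and the buffered medium spares the α-centre and the silyl ethers (Corey–Fuchs reaction, first stage).

**Step 7**
Reactants: 12 the dibromoalkene
Product: 14 ethyl (4S,5S)-5-[(tert-butyldimethylsilyl)oxy]-4-{3-[(tert-butyldiphenylsilyl)oxy]propyl}non-8-en-2-ynoate, via lithium acetylide 13 (not isolated)
Conditions: n-BuLi (2.2 equiv), THF, −78 °C; then ClCO2Et, −78 → 0 °C
Reagents that add atoms: ethyl chloroformate, CCOC(Cl)=O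
Why: Bromine–lithium exchange with 1,2-shift and deprotonation gives the acetylide 13, which is acylated by the chloroformate (Corey–Fuchs reaction, second stage, with electrophilic trapping).

**Step 8**
Reactants: 14 the ynoate
Product: 15 ethyl (2Z,4S,5S)-5-[(tert-butyldimethylsilyl)oxy]-4-{3-[(tert-butyldiphenylsilyl)oxy]propyl}-3-methylnona-2,8-dienoate
Conditions: Me2CuLi (from MeLi and CuI), THF, −78 °C; MeOH, −78 °C
Reagents that add atoms: lithium dimethylcuprate, [Li+].C[Cu-]C
Why: Syn carbocupration of the ynoate and cold protonation place the new methyl cis to H-2, so the ester ends up cis to the branched chain, the (Z)-enoate (stereospecific cuprate conjugate addition to an alkynoate).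

**Step 9**
Reactants: 15 the (Z)-dienoate
Product: 16 ethyl (2Z,4S,5S)-5-[(tert-butyldimethylsilyl)oxy]-4-{3-[(tert-butyldiphenylsilyl)oxy]propyl}-3-methyl-8-oxonon-2-enoate
Conditions: PdCl2 (10 mol%), CuCl, O2 (1 atm), DMF/H2O, rt
Reagents that add atoms: water, O
Why: The monosubstituted alkene is oxidised with Markovnikov selectivity to the methyl ketone, while the trisubstituted electron-poor enoate is inert (Wacker oxidation).

**Step 10**
Reactants: 16 the keto (Z)-enoate
Product: 19 ethyl 2-[(1S,2S,5S,6S)-5-[(tert-butyldimethylsilyl)oxy]-6-{3-[(tert-butyldiphenylsilyl)oxy]propyl}-2-hydroxy-1,2-dimethylcyclohexyl]acetate, via samarium ketyl 17 (not isolated), via samarium enolate 18 (not isolated)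
Conditions: SmI2 (3 equiv), HMPA (12 equiv), t-BuOH (2 equiv), THF, −78 → 0 °C
Reagents that add atoms: none
Why: Electron transfer from SmI2–HMPA to the methyl ketone gives the ketyl 17, whose radical carbon (C1) adds 6-exo-trig to the β-carbon (C2) of the (Z)-enoate, and a second electron transfer gives the enolate 18 that t-BuOH protonates, so two electrophilic carbons are joined by polarity reversal (SmI2 ketyl–olefin reductive cyclisation, a known reaction type). The six-membered ring should close through a chair in which the C3 chain, the C4 silyloxy group, the enoate carbon on C2 and the samarium-bound oxygen on C1 are all equatorial. The C2 centre is controlled by A(1,3) strain: the ester cis to C3 forces H-3 into the olefin plane, so the tethered ketyl must attack the face anti to the C3 propyl chain, which places CH2CO2Et trans to that chain and the C2 methyl axial. The C1 centre is controlled by the bulky, electron-rich O–Sm(HMPA)n group, which stays equatorial and anti to the enoate and so leaves OH cis to the C2 methyl. The step needs reduction of the ketone in preference to the hindered enoate and ring closure faster than further reduction of the ketyl; the enoate is harder to reduce than the ketone, the 6-exo tether is short, only two equivalents of proton donor are present, and the silyl ethers are inert.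

**Step 11**
Reactants: 19 the cyclohexanol
Product: 20 ethyl 2-[(1S,2S,5S,6S)-6-{3-[(tert-butyldiphenylsilyl)oxy]propyl}-2,5-dihydroxy-1,2-dimethylcyclohexyl]acetate
Conditions: HF·pyridine, pyridine, THF, 0 °C → rt
Reagents that add atoms: none
Why: Buffered HF·pyridine should cleave the secondary tert-butyldimethylsilyl ether, spare the more stable primary tert-butyldiphenylsilyl ether, and be too weakly acidic to lactonise the hydroxy ester (selective desilylation).

**Step 12**
Reactants: 20 the diol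
Product: 21 ethyl 2-[(1S,2S,6S)-6-{3-[(tert-butyldiphenylsilyl)oxy]propyl}-2-hydroxy-1,2-dimethyl-5-oxocyclohexyl]acetate
Conditions: Dess–Martin periodinane, NaHCO3, CH2Cl2, rt
Reagents that add atoms: none
Why: The neutral hypervalent iodine oxidant converts the secondary alcohol into the C4 ketone without touching the tertiary alcohol or epimerising C3 (Dess–Martin oxidation).

**Step 13**
Reactants: 21 the hydroxy ketone
Product: 22 ethyl 2-[(1S,2S,6S)-6-{3-[(tert-butyldiphenylsilyl)oxy]propyl}-1,2-dimethyl-5-oxo-2-[(triethylsilyl)oxy]cyclohexyl]acetate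
Conditions: Et3SiOTf, 2,6-lutidine, CH2Cl2, −78 → −20 °C
Reagents that add atoms: triethylsilyl trifluoromethanesulfonate, CC[Si](CC)(CC)OS(=O)(=O)C(F)(F)F
Why: The silyl triflate silylates the hindered tertiary alcohol at low temperature, where the weak base does not turn the ketone into its silyl enol ether (silyl ether protection).

**Step 14**
Reactants: 22 the silylated ketone; 23 diethyl (1-cyanoethyl)phosphonate
Product: 24 ethyl 2-[(1S,2S,5Z,6R)-6-{3-[(tert-butyldiphenylsilyl)oxy]propyl}-5-(1-cyanoethylidene)-1,2-dimethyl-2-[(triethylsilyl)oxy]cyclohexyl]acetate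
Conditions: NaH, THF, 0 °C; then 22, 0 → 65 °C
Reagents that add atoms: none
Why: The small, weakly basic phosphonate anion should add to the hindered ketone without enolising it, and the olefin should form with the slim nitrile on the side of the substituted C3 and the methyl on the side of the C5 methylene, the (Z) geometry of the later enal (Horner–Wadsworth–Emmons olefination).

**Step 15**
Reactants: 24 the nitrile ester
Product: 25 (2Z)-2-[(2R,3S,4S)-2-{3-[(tert-butyldiphenylsilyl)oxy]propyl}-3-(2-hydroxyethyl)-3,4-dimethyl-4-[(triethylsilyl)oxy]cyclohexylidene]propanenitrile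
Conditions: LiBH4, THF, 0 °C → rt
Reagents that add atoms: none
Why: LiBH4 reduces the ester to the primary alcohol and leaves the tetrasubstituted conjugated nitrile and the silyl ethers untouched (chemoselective hydride reduction).

**Step 16**
Reactants: 25 the primary alcohol
Product: 26 (2Z)-2-[(2R,3S,4S)-2-{3-[(tert-butyldiphenylsilyl)oxy]propyl}-3-(2-iodoethyl)-3,4-dimethyl-4-[(triethylsilyl)oxy]cyclohexylidene]propanenitrile
Conditions: I2, PPh3, imidazole, CH2Cl2, 0 °C → rt
Reagents that add atoms: iodine, II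
Why: Phosphine–iodine activation under imidazole buffering replaces the primary hydroxyl by iodide in an SN2 step (Appel-type iodination).

**Step 17**
Reactants: 27 prop-2-yn-1-ol
Product: 29 (E)-3-iodo-2-methylprop-2-en-1-ol, via alkenylalane 28 (not isolated)
Conditions: Me3Al (3 equiv), Cp2ZrCl2 (0.25 equiv), CH2Cl2, 0 °C → rt; then I2, THF, −30 → 0 °C
Reagents that add atoms: trimethylaluminium, C[Al](C)C; iodine, II
Why: Zirconium-catalysed syn methylalumination places aluminium on the terminal carbon, and iodinolysis with retention gives the (E)-iodoalkene (carboalumination–iodination).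

**Step 18**
Reactants: 29 the iodo allylic alcohol
Product: 30 (E)-3-iodo-2-methylprop-2-enal
Conditions: MnO2, CH2Cl2, rt
Reagents that add atoms: none
Why: MnO2 oxidises the allylic alcohol to the enal without affecting the vinyl iodide (allylic oxidation).

**Step 19**
Reactants: 31 (S)-citronellal [(3S)-3,7-dimethyloct-6-enal]
Product: 33 (3S)-3,7-dimethyloct-6-en-1-yne, via enol nonaflate 32 (not isolated)
Conditions: C4F9SO2F (1.3 equiv), P2-Et phosphazene base (2.5 equiv), DMF, −10 °C → rt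
Reagents that add atoms: none
Why: The phosphazene base enolises the aldehyde, the enolate is trapped as the enol nonaflate 32, and a second equivalent of base eliminates nonaflate to the terminal alkyne without touching the now propargylic stereocentre (enol sulfonate formation–elimination).

**Step 20**
Reactants: 33 the alkyne; 30 (E)-3-iodo-2-methylprop-2-enal
Product: 36 (1E,3S,4E,6S)-1-iodo-2,6,10-trimethylundeca-1,4,9-trien-3-ol, via alkenylborane 34 (not isolated), via alkenylzinc 35 (not isolated)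
Conditions: Cy2BH, toluene, 0 °C → rt; Me2Zn, −78 °C; (−)-MIB (5 mol%), then 30, −20 °C
Reagents that add atoms: none
Why: Syn hydroboration gives the (E)-alkenylborane 34, boron–zinc exchange gives 35, and the amino alcohol ligand should direct its addition to the Si face of the aldehyde, setting the carbinol centre (S) under catalyst control (catalytic asymmetric alkenylzinc addition).

**Step 21**
Reactants: 36 the dienyl alcohol
Product: 37 tert-butyl{[(1E,3S,4E,6S)-1-iodo-2,6,10-trimethylundeca-1,4,9-trien-3-yl]oxy}dimethylsilane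
Conditions: TBSCl, imidazole, DMF, rt
Reagents that add atoms: tert-butyl(chloro)dimethylsilane, CC(C)(C)[Si](C)(C)Cl
Why: Imidazole-promoted silylation protects the doubly allylic alcohol under non-acidic conditions (silyl ether protection).

**Step 22**
Reactants: 26 the primary iodide; 37 the vinyl iodide
Product: 39 (2Z)-2-[(2R,3S,4S)-3-[(3E,5S,6E,8S)-5-[(tert-butyldimethylsilyl)oxy]-4,8,12-trimethyltrideca-3,6,11-trien-1-yl]-2-{3-[(tert-butyldiphenylsilyl)oxy]propyl}-3,4-dimethyl-4-[(triethylsilyl)oxy]cyclohexylidene]propanenitrile, via alkylzinc iodide 38 (not isolated)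
Conditions: Zn dust (activated), THF/N,N-dimethylacetamide, 40 °C; then 37, Pd(PPh3)4 (5 mol%), rt → 40 °C
Reagents that add atoms: none
Why: Zinc inserts into the primary C–I bond in the presence of the nitrile and silyl ethers, and the palladium-catalysed sp3–sp2 coupling with the (E)-vinyl iodide proceeds with retention of olefin geometry (Negishi coupling).

**Step 23**
Reactants: 39 the coupled nitrile
Product: 41 (2Z)-2-[(2R,3S,4S)-3-[(3E,5S,6E,8S)-5-[(tert-butyldimethylsilyl)oxy]-4,8,12-trimethyltrideca-3,6,11-trien-1-yl]-2-{3-[(tert-butyldiphenylsilyl)oxy]propyl}-3,4-dimethyl-4-[(triethylsilyl)oxy]cyclohexylidene]propanal, via aluminium aldimine 40 (not isolated)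
Conditions: i-Bu2AlH (1.5 equiv), toluene, −78 → −40 °C; aq. tartaric acid, 0 °C
Reagents that add atoms: water, O
Why: One hydride adds to the nitrile to give the N-aluminated imine 40, which resists further reduction and should be hydrolysed to the enal with the olefin geometry retained (partial reduction of a nitrile).

**Step 24**
Reactants: 41 the tris-silyl enal
Product: 42 (2Z)-2-[(2R,3S,4S)-4-hydroxy-3-[(3E,5S,6E,8S)-5-hydroxy-4,8,12-trimethyltrideca-3,6,11-trien-1-yl]-2-(3-hydroxypropyl)-3,4-dimethylcyclohexylidene]propanal (target)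
Conditions: Bu4NF, AcOH, THF, 0 °C → rt
Reagents that add atoms: none
Why: Acetic acid-buffered fluoride should cleave the three silyl ethers without exposing the enal and the doubly allylic alcohol to strong base or acid (global desilylation).

**Compound list**

1 | oxan-2-one (δ-valerolactone) | O=C1CCCCO1 | starting material
2 | sodium 5-hydroxypentanoate | [Na+].[O-]C(=O)CCCCO | intermediate
3 | tert-butyldiphenylsilyl 5-[(tert-butyldiphenylsilyl)oxy]pentanoate | CC(C)(C)[Si](c1ccccc1)(c1ccccc1)OCCCCC(=O)O[Si](c1ccccc1)(c1ccccc1)C(C)(C)C | intermediate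
4 | 5-[(tert-butyldiphenylsilyl)oxy]pentanoic acid | CC(C)(C)[Si](c1ccccc1)(c1ccccc1)OCCCCC(O)=O | intermediate
5 | (R)-4-benzyl-1,3-thiazolidine-2-thione | S=C1SC[C@@H](Cc2ccccc2)N1 | starting material
6 | (R)-4-benzyl-3-{5-[(tert-butyldiphenylsilyl)oxy]pentanoyl}-1,3-thiazolidine-2-thione | CC(C)(C)[Si](c1ccccc1)(c1ccccc1)OCCCCC(=O)N1[C@H](Cc2ccccc2)CSC1=S | intermediate
7 | pent-4-enal | C=CCCC=O | starting material
8 | trichlorotitanium (Z)-enolate of 6 | Cl[Ti](Cl)(Cl)O/C(=C\CCCO[Si](c1ccccc1)(c1ccccc1)C(C)(C)C)N1[C@H](Cc2ccccc2)CSC1=S | intermediate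
9 | (R)-4-benzyl-3-[(2R,3S)-2-{3-[(tert-butyldiphenylsilyl)oxy]propyl}-3-hydroxyhept-6-enoyl]-1,3-thiazolidine-2-thione | C=CCC[C@H](O)[C@@H](CCCO[Si](c1ccccc1)(c1ccccc1)C(C)(C)C)C(=O)N1[C@H](Cc2ccccc2)CSC1=S | intermediate
10 | (R)-4-benzyl-3-[(2R,3S)-3-[(tert-butyldimethylsilyl)oxy]-2-{3-[(tert-butyldiphenylsilyl)oxy]propyl}hept-6-enoyl]-1,3-thiazolidine-2-thione | C=CCC[C@H](O[Si](C)(C)C(C)(C)C)[C@@H](CCCO[Si](c1ccccc1)(c1ccccc1)C(C)(C)C)C(=O)N1[C@H](Cc2ccccc2)CSC1=S | intermediate
11 | (2R,3S)-3-[(tert-butyldimethylsilyl)oxy]-2-{3-[(tert-butyldiphenylsilyl)oxy]propyl}hept-6-enal | C=CCC[C@H](O[Si](C)(C)C(C)(C)C)[C@@H](CCCO[Si](c1ccccc1)(c1ccccc1)C(C)(C)C)C=O | intermediate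
12 | (3S,4S)-1,1-dibromo-4-[(tert-butyldimethylsilyl)oxy]-3-{3-[(tert-butyldiphenylsilyl)oxy]propyl}octa-1,7-diene | C=CCC[C@H](O[Si](C)(C)C(C)(C)C)[C@@H](CCCO[Si](c1ccccc1)(c1ccccc1)C(C)(C)C)C=C(Br)Br | intermediate
13 | lithium acetylide of (3S,4S)-4-[(tert-butyldimethylsilyl)oxy]-3-{3-[(tert-butyldiphenylsilyl)oxy]propyl}oct-7-en-1-yne | [Li]C#C[C@H](CCCO[Si](c1ccccc1)(c1ccccc1)C(C)(C)C)[C@@H](O[Si](C)(C)C(C)(C)C)CCC=C | intermediate
14 | ethyl (4S,5S)-5-[(tert-butyldimethylsilyl)oxy]-4-{3-[(tert-butyldiphenylsilyl)oxy]propyl}non-8-en-2-ynoate | CCOC(=O)C#C[C@H](CCCO[Si](c1ccccc1)(c1ccccc1)C(C)(C)C)[C@@H](O[Si](C)(C)C(C)(C)C)CCC=C | intermediate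
15 | ethyl (2Z,4S,5S)-5-[(tert-butyldimethylsilyl)oxy]-4-{3-[(tert-butyldiphenylsilyl)oxy]propyl}-3-methylnona-2,8-dienoate | CCOC(=O)/C=C(/C)[C@H](CCCO[Si](c1ccccc1)(c1ccccc1)C(C)(C)C)[C@@H](O[Si](C)(C)C(C)(C)C)CCC=C | intermediate
16 | ethyl (2Z,4S,5S)-5-[(tert-butyldimethylsilyl)oxy]-4-{3-[(tert-butyldiphenylsilyl)oxy]propyl}-3-methyl-8-oxonon-2-enoate | CCOC(=O)/C=C(/C)[C@H](CCCO[Si](c1ccccc1)(c1ccccc1)C(C)(C)C)[C@@H](O[Si](C)(C)C(C)(C)C)CCC(C)=O | intermediate
17 | samarium ketyl of 16 (carbon radical at the former ketone carbon, O–SmI2) | CCOC(=O)/C=C(/C)[C@H](CCCO[Si](c1ccccc1)(c1ccccc1)C(C)(C)C)[C@@H](O[Si](C)(C)C(C)(C)C)CC[C](C)O[Sm](I)I | intermediate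
18 | samarium ester enolate of 19 with samarium-bound tertiary alkoxide | CCOC(O[Sm](I)I)=C[C@@]1(C)[C@H](CCCO[Si](c2ccccc2)(c3ccccc3)C(C)(C)C)[C@@H](O[Si](C)(C)C(C)(C)C)CC[C@]1(C)O[Sm](I)I | intermediate
19 | ethyl 2-[(1S,2S,5S,6S)-5-[(tert-butyldimethylsilyl)oxy]-6-{3-[(tert-butyldiphenylsilyl)oxy]propyl}-2-hydroxy-1,2-dimethylcyclohexyl]acetate | CCOC(=O)C[C@@]1(C)[C@H](CCCO[Si](c2ccccc2)(c3ccccc3)C(C)(C)C)[C@@H](O[Si](C)(C)C(C)(C)C)CC[C@]1(C)O | intermediate
20 | ethyl 2-[(1S,2S,5S,6S)-6-{3-[(tert-butyldiphenylsilyl)oxy]propyl}-2,5-dihydroxy-1,2-dimethylcyclohexyl]acetate | CCOC(=O)C[C@@]1(C)[C@H](CCCO[Si](c2ccccc2)(c3ccccc3)C(C)(C)C)[C@@H](O)CC[C@]1(C)O | intermediate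
21 | ethyl 2-[(1S,2S,6S)-6-{3-[(tert-butyldiphenylsilyl)oxy]propyl}-2-hydroxy-1,2-dimethyl-5-oxocyclohexyl]acetate | CCOC(=O)C[C@@]1(C)[C@H](CCCO[Si](c2ccccc2)(c3ccccc3)C(C)(C)C)C(=O)CC[C@]1(C)O | intermediate
22 | ethyl 2-[(1S,2S,6S)-6-{3-[(tert-butyldiphenylsilyl)oxy]propyl}-1,2-dimethyl-5-oxo-2-[(triethylsilyl)oxy]cyclohexyl]acetate | CCOC(=O)C[C@@]1(C)[C@H](CCCO[Si](c2ccccc2)(c3ccccc3)C(C)(C)C)C(=O)CC[C@]1(C)O[Si](CC)(CC)CC | intermediate
23 | diethyl (1-cyanoethyl)phosphonate | CCOP(=O)(OCC)C(C)C#N | starting material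
24 | ethyl 2-[(1S,2S,5Z,6R)-6-{3-[(tert-butyldiphenylsilyl)oxy]propyl}-5-(1-cyanoethylidene)-1,2-dimethyl-2-[(triethylsilyl)oxy]cyclohexyl]acetate | CCOC(=O)C[C@@]1(C)[C@H](CCCO[Si](c2ccccc2)(c3ccccc3)C(C)(C)C)/C(=C(/C)C#N)CC[C@]1(C)O[Si](CC)(CC)CC | intermediate
25 | (2Z)-2-[(2R,3S,4S)-2-{3-[(tert-butyldiphenylsilyl)oxy]propyl}-3-(2-hydroxyethyl)-3,4-dimethyl-4-[(triethylsilyl)oxy]cyclohexylidene]propanenitrile | OCC[C@@]1(C)[C@H](CCCO[Si](c2ccccc2)(c3ccccc3)C(C)(C)C)/C(=C(/C)C#N)CC[C@]1(C)O[Si](CC)(CC)CC | intermediate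
26 | (2Z)-2-[(2R,3S,4S)-2-{3-[(tert-butyldiphenylsilyl)oxy]propyl}-3-(2-iodoethyl)-3,4-dimethyl-4-[(triethylsilyl)oxy]cyclohexylidene]propanenitrile | ICC[C@@]1(C)[C@H](CCCO[Si](c2ccccc2)(c3ccccc3)C(C)(C)C)/C(=C(/C)C#N)CC[C@]1(C)O[Si](CC)(CC)CC | intermediate
27 | prop-2-yn-1-ol | C#CCO | starting material
28 | [(E)-3-(dimethylalumanyloxy)-2-methylprop-1-enyl]dimethylalumane | C[Al](C)/C=C(\C)CO[Al](C)C | intermediate
29 | (E)-3-iodo-2-methylprop-2-en-1-ol | I/C=C(\C)CO | intermediate
30 | (E)-3-iodo-2-methylprop-2-enal | I/C=C(\C)C=O | intermediate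
31 | (S)-citronellal [(3S)-3,7-dimethyloct-6-enal] | C[C@@H](CCC=C(C)C)CC=O | starting material
32 | (3S)-3,7-dimethylocta-1,6-dien-1-yl nonafluorobutane-1-sulfonate (E/Z mixture at the enol double bond) | C[C@@H](CCC=C(C)C)C=COS(=O)(=O)C(F)(F)C(F)(F)C(F)(F)C(F)(F)F | intermediate
33 | (3S)-3,7-dimethyloct-6-en-1-yne | C#C[C@@H](C)CCC=C(C)C | intermediate
34 | dicyclohexyl[(1E,3S)-3,7-dimethylocta-1,6-dien-1-yl]borane | C1CCCCC1B(/C=C/[C@@H](C)CCC=C(C)C)C1CCCCC1 | intermediate
35 | [(1E,3S)-3,7-dimethylocta-1,6-dien-1-yl](methyl)zinc | C[Zn]/C=C/[C@@H](C)CCC=C(C)C | intermediate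
36 | (1E,3S,4E,6S)-1-iodo-2,6,10-trimethylundeca-1,4,9-trien-3-ol | CC(C)=CCC[C@H](C)/C=C/[C@H](O)/C(C)=C/I | intermediate
37 | tert-butyl{[(1E,3S,4E,6S)-1-iodo-2,6,10-trimethylundeca-1,4,9-trien-3-yl]oxy}dimethylsilane | CC(C)=CCC[C@H](C)/C=C/[C@H](O[Si](C)(C)C(C)(C)C)/C(C)=C/I | intermediate
38 | alkylzinc iodide from 26 (iodozinc in place of iodine) | I[Zn]CC[C@@]1(C)[C@H](CCCO[Si](c2ccccc2)(c3ccccc3)C(C)(C)C)/C(=C(/C)C#N)CC[C@]1(C)O[Si](CC)(CC)CC | intermediate
39 | (2Z)-2-[(2R,3S,4S)-3-[(3E,5S,6E,8S)-5-[(tert-butyldimethylsilyl)oxy]-4,8,12-trimethyltrideca-3,6,11-trien-1-yl]-2-{3-[(tert-butyldiphenylsilyl)oxy]propyl}-3,4-dimethyl-4-[(triethylsilyl)oxy]cyclohexylidene]propanenitrile | CC(C)=CCC[C@H](C)/C=C/[C@H](O[Si](C)(C)C(C)(C)C)/C(C)=C/CC[C@@]1(C)[C@H](CCCO[Si](c2ccccc2)(c3ccccc3)C(C)(C)C)/C(=C(/C)C#N)CC[C@]1(C)O[Si](CC)(CC)CC | intermediate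
40 | N-(diisobutylalumanyl) aldimine of 41 | CC(C)=CCC[C@H](C)/C=C/[C@H](O[Si](C)(C)C(C)(C)C)/C(C)=C/CC[C@@]1(C)[C@H](CCCO[Si](c2ccccc2)(c3ccccc3)C(C)(C)C)/C(=C(/C)C=N[Al](CC(C)C)CC(C)C)CC[C@]1(C)O[Si](CC)(CC)CC | intermediate
41 | (2Z)-2-[(2R,3S,4S)-3-[(3E,5S,6E,8S)-5-[(tert-butyldimethylsilyl)oxy]-4,8,12-trimethyltrideca-3,6,11-trien-1-yl]-2-{3-[(tert-butyldiphenylsilyl)oxy]propyl}-3,4-dimethyl-4-[(triethylsilyl)oxy]cyclohexylidene]propanal | CC(C)=CCC[C@H](C)/C=C/[C@H](O[Si](C)(C)C(C)(C)C)/C(C)=C/CC[C@@]1(C)[C@H](CCCO[Si](c2ccccc2)(c3ccccc3)C(C)(C)C)/C(=C(/C)C=O)CC[C@]1(C)O[Si](CC)(CC)CC | intermediate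
42 | (2Z)-2-[(2R,3S,4S)-4-hydroxy-3-[(3E,5S,6E,8S)-5-hydroxy-4,8,12-trimethyltrideca-3,6,11-trien-1-yl]-2-(3-hydroxypropyl)-3,4-dimethylcyclohexylidene]propanal | CC(C)=CCC[C@H](C)/C=C/[C@H](O)/C(C)=C/CC[C@@]1(C)[C@H](CCCO)/C(=C(/C)C=O)CC[C@]1(C)O | target

**Step count and risks**

Total step count: 24. Longest linear sequence: 19 steps (steps 1–16, then 22–24).

Steps most likely to fail:

1. Step 10. The ketyl may be reduced further to the open-chain alcohol before it closes onto the hindered β,β-disubstituted enoate, or the face selection at C2 may be incomplete. Fallback, from 16 back to 19: the ketyl is generated as a neutral O-stannyl ketyl in a radical chain instead of by electron transfer. Heating 16 with Bu3SnH and azobisisobutyronitrile in benzene at 80 °C should give, by 6-exo addition and hydrogen abstraction from the tin hydride, the tributylstannyl ether of the cyclohexanol F1, which is hydrolysed on aqueous work-up and silica gel to 19.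

2. Step 14. Addition of the stabilised anion to the hindered ketone may be too slow, so that C3 epimerises on prolonged heating, or the olefin geometry may be poorly controlled. Fallback, from 22 back to 24: isopropenylmagnesium bromide with CeCl3 (THF, −78 °C) adds to the ketone in preference to the ester and gives the tertiary allylic alcohol F2 (either carbinol epimer). Oxidative 1,3-transposition with pyridinium chlorochromate, [C5H5NH][CrO3Cl] (NaOAc, CH2Cl2), gives the enal ester F3, whose (Z) isomer is separated. Iodine in aqueous ammonia/THF then converts the aldehyde into the nitrile 24.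

3. Step 24. During the slow cleavage of the hindered tertiary silyl ether the basic fluoride may isomerise or deconjugate the enal. Fallback, from 39 to 42: the last two operations are reversed. Bu4NF (THF, rt → 40 °C) removes the three silyl groups from the base-stable nitrile to give the trihydroxy nitrile F4, and excess i-Bu2AlH (toluene/CH2Cl2, −78 → −20 °C) followed by mild acidic hydrolysis then gives 42 directly.

**Further compounds**

F1 | step 10 | ethyl 2-[(1S,2S,5S,6S)-5-[(tert-butyldimethylsilyl)oxy]-6-{3-[(tert-butyldiphenylsilyl)oxy]propyl}-1,2-dimethyl-2-[(tributylstannyl)oxy]cyclohexyl]acetate | CCOC(=O)C[C@@]1(C)[C@H](CCCO[Si](c2ccccc2)(c3ccccc3)C(C)(C)C)[C@@H](O[Si](C)(C)C(C)(C)C)CC[C@]1(C)O[Sn](CCCC)(CCCC)CCCC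
F2 | step 14 | ethyl 2-[(1S,2S,6S)-6-{3-[(tert-butyldiphenylsilyl)oxy]propyl}-5-hydroxy-1,2-dimethyl-5-(prop-1-en-2-yl)-2-[(triethylsilyl)oxy]cyclohexyl]acetate (carbinol configuration at C5 not defined) | CCOC(=O)C[C@@]1(C)[C@H](CCCO[Si](c2ccccc2)(c3ccccc3)C(C)(C)C)C(O)(C(C)=C)CC[C@]1(C)O[Si](CC)(CC)CC
F3 | step 14 | ethyl 2-[(1S,2S,5Z,6R)-6-{3-[(tert-butyldiphenylsilyl)oxy]propyl}-1,2-dimethyl-5-(1-oxopropan-2-ylidene)-2-[(triethylsilyl)oxy]cyclohexyl]acetate | CCOC(=O)C[C@@]1(C)[C@H](CCCO[Si](c2ccccc2)(c3ccccc3)C(C)(C)C)/C(=C(/C)C=O)CC[C@]1(C)O[Si](CC)(CC)CC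
F4 | step 24 | (2Z)-2-[(2R,3S,4S)-4-hydroxy-3-[(3E,5S,6E,8S)-5-hydroxy-4,8,12-trimethyltrideca-3,6,11-trien-1-yl]-2-(3-hydroxypropyl)-3,4-dimethylcyclohexylidene]propanenitrile | CC(C)=CCC[C@H](C)/C=C/[C@H](O)/C(C)=C/CC[C@@]1(C)[C@H](CCCO)/C(=C(/C)C#N)CC[C@]1(C)O
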